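At 1.3 min the easy comparison is already there: Monday's run, with twice the starting material of Friday's run and the same free catalyst, holds 1.40 times Friday's target, a reading with the scatter of two small numbers. So the target at that time grows less than in proportion to the charge. The decision for the next flask is whether to raise the charge to 3.00 M at 0.00300 M free catalyst for 20 min, and it hangs on how much target that charge gives in the same time.

| flask | starting material | free catalyst | time |
|---|---|---|---|
| Friday's | 0.600 M | 0.00300 M |  |
| Monday's | 1.20 M | 0.00300 M |  |
| Wednesday's | 0.600 M | 0.00450 M |  |
| Sunday's | 3.00 M | 0.00300 M | 20 min |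

| run | time / min | [target] / M |
|---|---|---|
| Friday's run | 0.80 | 0.0260 |
| Friday's run | 1.3 | 0.0430 |
| Friday's run | 2.0 | 0.0709 |
| Friday's run | 3.2 | 0.1004 |
| Friday's run | 5.0 | 0.1479 |
| Friday's run | 8.0 | 0.2128 |
| Friday's run | 13 | 0.3031 |
| Friday's run | 20 | 0.3876 |
| Monday's run | 0.80 | 0.0372 |
| Monday's run | 1.3 | 0.0604 |
| Monday's run | 2.0 | 0.0928 |
| Monday's run | 3.2 | 0.1445 |
| Monday's run | 5.0 | 0.2238 |
| Monday's run | 8.0 | 0.3432 |
| Monday's run | 13 | 0.5217 |
| Monday's run | 20 | 0.7072 |
| Wednesday's run | 0.80 | 0.0382 |
| Wednesday's run | 1.3 | 0.0585 |
| Wednesday's run | 2.0 | 0.0937 |
| Wednesday's run | 3.2 | 0.1405 |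
| Wednesday's run | 5.0 | 0.2078 |
| Wednesday's run | 8.0 | 0.2900 |
| Wednesday's run | 13 | 0.3879 |
| Wednesday's run | 20 | 0.4627 |

(standard deviation of a reading: 0.002 M)

* order of the initial rate in [free catalyst], near the charge of the Friday's run, the rate being that where two percent of its starting material are target
* order of the initial rate in [starting material], near the charge of the Friday's run, the rate being that where two percent of its starting material are target (one fixed amount of target, the same in the runs compared)
* target in the Sunday's run at 20 min, as a share of the starting material charged

The reckoning here takes a hyperbolic rate in starting material, which that ratio turns into a half-saturation concentration (the Michaelis constant), the starting material at which the rate stands at half its ceiling, 0.816 M. Friday's early rate then puts the ceiling at 0.0780 M min⁻¹. Integrated in closed form, this rate says that the load, target + Km·ln(charge/(charge − target)), equals ceiling × time, which is 1.56 M at 20 min.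

The last readings give a load of 1.23 M in Friday's run and 1.43 M in Monday's run, so the larger charge stands closer to that figure, and both fall short. Sunday's load is placed between Monday's and the ceiling's, which gives 1.07 M to 1.16 M of target, or 35.7% to 38.7% of the charge. Even the low end exceeds Monday's 0.7072 M, so the larger charge goes in and the free catalyst stays as it was.

The forecast sets 37% (range 31% to 43%), with orders 0.95 in free catalyst and 0.6 in starting material, on early rates “indicating saturation”.

Sunday's run gives 38.0% at 20 min, or 1.14 M of target.

    free catalyst + starting material ⇌ catalyst-substrate complex, settled at all times (2.760 M⁻¹)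
    catalyst-substrate complex + starting material ⇌ doubly bound catalyst, settled at all times (3.000 M⁻¹)
    doubly bound catalyst → target + catalyst-substrate complex (19.80 min⁻¹)
    free catalyst + starting material → spent catalyst + starting material (0.1242 M⁻¹ min⁻¹)
    starting material → target (0.003480 min⁻¹)

The orders are 0.94 in free catalyst and 0.71 in starting material, and the step to spent catalyst moves the readings by 7.7 times their scatter, as a root mean square. Sunday's load comes to 1.53 M, more than Monday's 1.43 M and less than the ceiling's 1.56 M. Wednesday's run has 1.50 times Friday's free catalyst, and its load at half conversion is 0.865 M, which at that multiple of the ceiling gives 7.39 min, while the target reaches that share at 8.43 min.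

The earlier runs and the new flask were generated by integration on assumed constants; the scatter is artificial.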